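**Retrosynthetic overview**
- δ-Lactone and ring B are made last in one acid-triggered cation cascade: an allylic γ-lactone on C9 ionises to the C10 allyl cation, the prenyl chain closes C5–C10, the C4 cation gives the isopropenyl group, and the C9 cation is trapped by the C3 acid.
- The bicyclo[2.2.2]octane is made before that: a C8 oxyallyl cation from a cis-epoxy ketone is captured by the C12 isopropenyl group (C8–C15 bond), and the C16 cation gives the exocyclic alkene.
- Ring C comes from (R)-limonene oxide (sets C12); C5/C6 come from allylMgBr, C1–C3/C10/C20 from ethyl levulinate, C4/C18/C19 from 2-methyl-2-butene.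
- Order of ring formation: ring C (chiral pool) → bicyclo[2.2.2]octane → ring B → δ-lactone; the C15 ketone and C14 acetate are set at the end.

Assumption: atoms are labelled by atisane numbering (C8/C12 bridgeheads, C9 lactone carbon, C14 acetoxy carbon, C15 ketone); the SMILES fixes C12 as R, which is the centre of (R)-(+)-limonene.

**Route**

Step 1
Reactants: 1 (R)-(+)-limonene 1,2-oxide (cis/trans mixture)
Product: 2 (5R)-2-methylidene-5-(prop-1-en-2-yl)cyclohexan-1-ol
Conditions: LiN(iPr)2, Et2O, 0 °C → reflux; aq. work-up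
Reagents that add atoms: none
Why: Base-promoted epoxide-to-allylic-alcohol rearrangement, in which the lithium amide removes the least hindered methyl hydrogen, gives the exocyclic allylic alcohol, and the carbinol epimers are carried on together because that centre is destroyed in step 2 while the limonene centre is untouched.

Step 2
Reactants: 2 (5R)-2-methylidene-5-(prop-1-en-2-yl)cyclohexan-1-ol
Product: 3 (5R)-2-methylidene-5-(prop-1-en-2-yl)cyclohexan-1-one
Conditions: Dess–Martin periodinane, pyridine, CH2Cl2, 0 °C; used at once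
Reagents that add atoms: none
Why: Dess–Martin oxidation of the secondary allylic alcohol under buffered conditions gives the exocyclic enone without isomerisation to carvone and creates no stereocentre.

Step 3
Reactants: 3 (5R)-2-methylidene-5-(prop-1-en-2-yl)cyclohexan-1-one; 4 allylmagnesium bromide
Product: 6 (5R)-2-(but-3-en-1-yl)-5-(prop-1-en-2-yl)cyclohex-2-en-1-one, via trimethylsilyl enol ether 5 (not isolated)
Conditions: allylMgBr, CuBr·SMe2, Me3SiCl, THF, −78 °C; then Pd(OAc)2 (10 mol %), O2, DMSO, rt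
Reagents that add atoms: none
Why: Chlorosilane-accelerated conjugate addition of the allylcopper reagent to the unhindered exocyclic enone joins C6 to C7 and traps the enolate regiospecifically, and Saegusa–Ito dehydrosilylation then returns the more stable endocyclic enone without creating a stereocentre.

Step 4
Reactants: 6 (5R)-2-(but-3-en-1-yl)-5-(prop-1-en-2-yl)cyclohex-2-en-1-one
Product: 7 (1R,5R)-2-(but-3-en-1-yl)-5-(prop-1-en-2-yl)cyclohex-2-en-1-ol
Conditions: NaBH4, CeCl3·7H2O, MeOH, −78 → 0 °C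
Reagents that add atoms: none
Why: Luche 1,2-reduction delivers hydride axially to the half-chair enone on the face anti to the isopropenyl group, exactly as carvone gives cis-carveol, so the new carbinol centre (C9) carries OH cis to isopropenyl.

Step 5
Reactants: 7 (1R,5R)-2-(but-3-en-1-yl)-5-(prop-1-en-2-yl)cyclohex-2-en-1-ol
Product: 8 (1R,2R,4S,6S)-1-(but-3-en-1-yl)-4-(prop-1-en-2-yl)-7-oxabicyclo[4.1.0]heptan-2-ol
Conditions: VO(acac)2 (2 mol %), t-BuOOH, CH2Cl2, 0 °C → rt
Reagents that add atoms: tert-butyl hydroperoxide CC(C)(C)OO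
Why: Vanadium-catalysed hydroxyl-directed epoxidation oxidises only the ring alkene of the allylic alcohol and delivers oxygen syn to the OH, so C8 and C14 are set with the epoxide cis to both OH and isopropenyl while the terminal and isopropenyl alkenes are untouched.

Step 6
Reactants: 8 (1R,2R,4S,6S)-1-(but-3-en-1-yl)-4-(prop-1-en-2-yl)-7-oxabicyclo[4.1.0]heptan-2-ol
Product: 9 (1S,4R,6S)-1-(but-3-en-1-yl)-4-(prop-1-en-2-yl)-7-oxabicyclo[4.1.0]heptan-2-one
Conditions: Dess–Martin periodinane, pyridine, CH2Cl2, rt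
Reagents that add atoms: none
Why: Dess–Martin oxidation of the secondary alcohol gives the cis-epoxy ketone and leaves the epoxide stereocentres untouched.

Step 7
Reactants: 9 (1S,4R,6S)-1-(but-3-en-1-yl)-4-(prop-1-en-2-yl)-7-oxabicyclo[4.1.0]heptan-2-one
Product: 12 (1S,4R,7S)-1-(but-3-en-1-yl)-5-methylidene-7-(triethylsilyloxy)bicyclo[2.2.2]octan-2-one, via epoxy enol silane 10 (not isolated), via bis-silyl enol ether 11 (not isolated)
Conditions: LiN(SiMe3)2, Et3SiCl, THF, −78 °C; then Et3SiOTf (1.1 equiv), 2,6-di-tert-butyl-4-methylpyridine, CH2Cl2, −78 → −30 °C; aq. citric acid work-up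
Reagents that add atoms: triethylsilyl trifluoromethanesulfonate CC[Si](CC)(CC)OS(=O)(=O)C(F)(F)F
Why: Proposed new method: the silyl triflate opens the epoxy enol silane at the tertiary C8–O bond to a 2-silyloxyallyl cation (the first stage of known epoxy-enolsilane (4+3) cycloadditions), which the C12 isopropenyl group held on the same ring attacks at C8 through a boat conformer in a cation–olefin cyclization akin to an interrupted Nazarov capture, the C16 cation then losing a methyl proton to the hindered base, so that C12 dictates the face of the new C8–C15 bond, C14 keeps its oxygen on that same face, and attack at the other cation terminus or by the butenyl chain is disfavoured because it would give a bridgehead enol ether.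

Step 8
Reactants: 12 (1S,4R,7S)-1-(but-3-en-1-yl)-5-methylidene-7-(triethylsilyloxy)bicyclo[2.2.2]octan-2-one
Product: 13 2,4,6-triisopropylbenzenesulfonylhydrazone of 12
Conditions: 2,4,6-triisopropylbenzenesulfonohydrazide, THF, 4 Å molecular sieves, rt
Reagents that add atoms: 2,4,6-triisopropylbenzenesulfonohydrazide CC(C)c1cc(C(C)C)c(S(=O)(=O)NN)c(C(C)C)c1
Why: Hydrazone condensation of the ketone under neutral conditions keeps the silyl ether and changes no stereocentre.

Step 9
Reactants: 13 2,4,6-triisopropylbenzenesulfonylhydrazone of 12; 14 ethyl levulinate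
Product: 17 5-methyl-5-[1-(but-3-en-1-yl)-5-methylidene-7-(triethylsilyloxy)bicyclo[2.2.2]oct-2-en-2-yl]dihydrofuran-2(3H)-one, via alkenyllithium 15 (not isolated), via lithium alkoxide 16 (not isolated)
Conditions: n-BuLi (2.2 equiv), THF, −78 → 0 °C; then ethyl levulinate, −78 °C → rt; aq. NH4Cl
Reagents that add atoms: none
Why: The Shapiro reaction (deprotonation at the only α-CH2, then loss of sulfinate and N2) gives the C9 alkenyllithium and the C9=C11 alkene, this adds to the ketone of ethyl levulinate faster than to its ester, and the tertiary alkoxide closes the γ-lactone, the new C10 centre forming as both epimers, which is harmless because it is ionised in step 12.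

Step 10
Reactants: 17 5-methyl-5-[1-(but-3-en-1-yl)-5-methylidene-7-(triethylsilyloxy)bicyclo[2.2.2]oct-2-en-2-yl]dihydrofuran-2(3H)-one
Product: 18 5-[1-(but-3-en-1-yl)-6-hydroxy-5-methylidene-7-(triethylsilyloxy)bicyclo[2.2.2]oct-2-en-2-yl]-5-methyldihydrofuran-2(3H)-one
Conditions: SeO2 (0.3 equiv), t-BuOOH, CH2Cl2, rt
Reagents that add atoms: tert-butyl hydroperoxide CC(C)(C)OO
Why: SeO2 allylic hydroxylation (ene reaction then [2,3]-sigmatropic shift) of the exocyclic methylene at its only non-bridgehead allylic CH2 (C15) brings oxygen in from the face remote from the silyloxy group, so the hydroxyl points toward the C9=C11 bridge, while the C9=C11 alkene has no usable allylic hydrogen and the terminal alkene reacts far more slowly.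

Step 11
Reactants: 18 5-[1-(but-3-en-1-yl)-6-hydroxy-5-methylidene-7-(triethylsilyloxy)bicyclo[2.2.2]oct-2-en-2-yl]-5-methyldihydrofuran-2(3H)-one; 19 2-methyl-2-butene
Product: 20 5-[6-hydroxy-1-(4-methylpent-3-en-1-yl)-5-methylidene-7-(triethylsilyloxy)bicyclo[2.2.2]oct-2-en-2-yl]-5-methyldihydrofuran-2(3H)-one
Conditions: second-generation Grubbs catalyst (H2IMes)(PCy3)Cl2Ru=CHPh (5 mol %), 2-methyl-2-butene/CH2Cl2, 40 °C
Reagents that add atoms: none
Why: Olefin cross-metathesis of the monosubstituted alkene with excess 2-methyl-2-butene gives the prenyl terminus, the 1,1-disubstituted and trisubstituted alkenes being inert under these conditions, and no stereocentre is touched.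

Step 12
Reactants: 20 5-[6-hydroxy-1-(4-methylpent-3-en-1-yl)-5-methylidene-7-(triethylsilyloxy)bicyclo[2.2.2]oct-2-en-2-yl]-5-methyldihydrofuran-2(3H)-one
Product: 22 14,15-dihydroxy-3,4-seco-atisa-4(18),16-dien-3,9-olide, via seco acid 21 (not isolated)
Conditions: TsOH·H2O (0.3 equiv), (CF3)2CHOH–CH2Cl2 (1:4), 0 °C → rt
Reagents that add atoms: none
Why: Proposed new method: acid ionises the tertiary allylic γ-lactone to the C10–C9–C11 allyl cation and frees the C3 acid, the prenyl alkene attacks C10 through a chair transition state (methyl inside the allyl cation becoming axial, the C4 cation equatorial, and the face chosen so that the hydroxylated C15 bridge stays equatorial instead of being pushed into the new ring), the C4 cation loses a proton to give the isopropenyl group, and protonation of the 9(11)-alkene then gives the tertiary C9 cation that the acid can reach only from the face of its own C1 chain, closing the cis δ-lactone and setting C5, C10 and C9 while the acid also removes the silyl group, the closest known chemistry being allyl-cation-initiated cation–olefin cyclization and acid-mediated lactonization of 9(11)-ene seco acids.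

Step 13
Reactants: 22 14,15-dihydroxy-3,4-seco-atisa-4(18),16-dien-3,9-olide
Product: 23 14-hydroxy-15-oxo-3,4-seco-atisa-4(18),16-dien-3,9-olide
Conditions: MnO2 (activated, excess), CH2Cl2, rt
Reagents that add atoms: none
Why: MnO2 oxidation is selective for the allylic C15 alcohol, giving the exo-methylene ketone while the saturated hindered C14 alcohol is left and no stereocentre is formed.

Step 14
Reactants: 23 14-hydroxy-15-oxo-3,4-seco-atisa-4(18),16-dien-3,9-olide
Product: 24 crotobarin
Conditions: Ac2O, DMAP, pyridine, CH2Cl2, rt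
Reagents that add atoms: acetic anhydride CC(=O)OC(C)=O
Why: DMAP-catalysed acetylation of the secondary C14 alcohol proceeds with retention at carbon and completes the target.

**Compound list**

1 | (4R)-1-methyl-4-(prop-1-en-2-yl)-7-oxabicyclo[4.1.0]heptane, (R)-(+)-limonene 1,2-oxide, cis/trans mixture | CC(=C)[C@@H]1CCC2(C)OC2C1 | starting material
2 | (5R)-2-methylidene-5-(prop-1-en-2-yl)cyclohexan-1-ol (both C1 epimers) | OC1C[C@H](C(C)=C)CCC1=C | intermediate
3 | (5R)-2-methylidene-5-(prop-1-en-2-yl)cyclohexan-1-one | O=C1C[C@H](C(C)=C)CCC1=C | intermediate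
4 | allylmagnesium bromide | C=CC[Mg]Br | starting material
5 | {[(5R)-2-(but-3-en-1-yl)-5-(prop-1-en-2-yl)cyclohex-1-en-1-yl]oxy}trimethylsilane | C[Si](C)(C)OC1=C(CCC=C)CC[C@@H](C(C)=C)C1 | intermediate
6 | (5R)-2-(but-3-en-1-yl)-5-(prop-1-en-2-yl)cyclohex-2-en-1-one | O=C1C[C@H](C(C)=C)CC=C1CCC=C | intermediate
7 | (1R,5R)-2-(but-3-en-1-yl)-5-(prop-1-en-2-yl)cyclohex-2-en-1-ol (OH cis to isopropenyl) | O[C@@H]1C[C@H](C(C)=C)CC=C1CCC=C | intermediate
8 | (1R,2R,4S,6S)-1-(but-3-en-1-yl)-4-(prop-1-en-2-yl)-7-oxabicyclo[4.1.0]heptan-2-ol (OH, epoxide and isopropenyl all cis) | O[C@@H]1C[C@H](C(C)=C)C[C@@H]2O[C@]12CCC=C | intermediate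
9 | (1S,4R,6S)-1-(but-3-en-1-yl)-4-(prop-1-en-2-yl)-7-oxabicyclo[4.1.0]heptan-2-one (epoxide cis to isopropenyl) | O=C1C[C@H](C(C)=C)C[C@@H]2O[C@]12CCC=C | intermediate
10 | {[(1S,4R,6S)-1-(but-3-en-1-yl)-4-(prop-1-en-2-yl)-7-oxabicyclo[4.1.0]hept-2-en-2-yl]oxy}triethylsilane | CC[Si](CC)(CC)OC1=C[C@H](C(C)=C)C[C@@H]2O[C@]12CCC=C | intermediate
11 | (1S,4R,7S)-1-(but-3-en-1-yl)-5-methylidene-2,7-bis(triethylsilyloxy)bicyclo[2.2.2]oct-2-ene | C=C1C[C@]2(CCC=C)C(O[Si](CC)(CC)CC)=C[C@H]1C[C@@H]2O[Si](CC)(CC)CC | intermediate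
12 | (1S,4R,7S)-1-(but-3-en-1-yl)-5-methylidene-7-(triethylsilyloxy)bicyclo[2.2.2]octan-2-one (silyloxy group pointing to the methylidene-bearing bridge) | C=C1C[C@]2(CCC=C)C(=O)C[C@H]1C[C@@H]2O[Si](CC)(CC)CC | intermediate
13 | 2,4,6-triisopropylbenzenesulfonylhydrazone of 12 (ring stereocentres as in 12) | C=C1C[C@]2(CCC=C)C(=NNS(=O)(=O)c3c(C(C)C)cc(C(C)C)cc3C(C)C)C[C@H]1C[C@@H]2O[Si](CC)(CC)CC | intermediate
14 | ethyl levulinate (ethyl 4-oxopentanoate) | CCOC(=O)CCC(C)=O | starting material
15 | [1-(but-3-en-1-yl)-5-methylidene-7-(triethylsilyloxy)bicyclo[2.2.2]oct-2-en-2-yl]lithium (ring stereocentres as in 12) | C=C1C[C@]2(CCC=C)C([Li])=C[C@H]1C[C@@H]2O[Si](CC)(CC)CC | intermediate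
16 | lithium alkoxide of ethyl 4-hydroxy-4-[1-(but-3-en-1-yl)-5-methylidene-7-(triethylsilyloxy)bicyclo[2.2.2]oct-2-en-2-yl]pentanoate | C=C1C[C@]2(CCC=C)C(C(C)(O[Li])CCC(=O)OCC)=C[C@H]1C[C@@H]2O[Si](CC)(CC)CC | intermediate
17 | 5-methyl-5-[1-(but-3-en-1-yl)-5-methylidene-7-(triethylsilyloxy)bicyclo[2.2.2]oct-2-en-2-yl]dihydrofuran-2(3H)-one (ring stereocentres as in 12; both lactone C5 epimers) | C=C1C[C@]2(CCC=C)C(C3(C)CCC(=O)O3)=C[C@H]1C[C@@H]2O[Si](CC)(CC)CC | intermediate
18 | 5-[1-(but-3-en-1-yl)-6-hydroxy-5-methylidene-7-(triethylsilyloxy)bicyclo[2.2.2]oct-2-en-2-yl]-5-methyldihydrofuran-2(3H)-one (6-OH pointing to the C2=C3 bridge) | C=C1[C@H](O)[C@]2(CCC=C)C(C3(C)CCC(=O)O3)=C[C@H]1C[C@@H]2O[Si](CC)(CC)CC | intermediate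
19 | 2-methyl-2-butene | CC=C(C)C | starting material
20 | 5-[6-hydroxy-1-(4-methylpent-3-en-1-yl)-5-methylidene-7-(triethylsilyloxy)bicyclo[2.2.2]oct-2-en-2-yl]-5-methyldihydrofuran-2(3H)-one | C=C1[C@H](O)[C@]2(CCC=C(C)C)C(C3(C)CCC(=O)O3)=C[C@H]1C[C@@H]2O[Si](CC)(CC)CC | intermediate
21 | 15-hydroxy-14-(triethylsilyloxy)-3,4-seco-atisa-4(18),9(11),16-trien-3-oic acid | C=C1[C@H](O)[C@]23CC[C@@H](C(=C)C)[C@](C)(CCC(=O)O)C2=C[C@H]1C[C@@H]3O[Si](CC)(CC)CC | intermediate
22 | 14,15-dihydroxy-3,4-seco-atisa-4(18),16-dien-3,9-olide | C=C1[C@H](O)[C@]23CC[C@@H](C(=C)C)[C@]4(C)CCC(=O)O[C@@]42C[C@H]1C[C@@H]3O | intermediate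
23 | 14-hydroxy-15-oxo-3,4-seco-atisa-4(18),16-dien-3,9-olide (O-deacetylcrotobarin) | C=C1C(=O)[C@]23CC[C@@H](C(=C)C)[C@]4(C)CCC(=O)O[C@@]42C[C@H]1C[C@@H]3O | intermediate
24 | crotobarin (14-acetoxy-15-oxo-3,4-seco-atisa-4(18),16-dien-3,9-olide) | C=C1C(=O)[C@]23CC[C@@H](C(=C)C)[C@]4(C)CCC(=O)O[C@@]42C[C@H]1C[C@@H]3OC(C)=O | target

**Step count**
Total steps: 14. Longest linear sequence: 14 steps (1 → 24).

**Steps most likely to fail, with fallbacks**

Step 7. The oxyallyl cation may lose a proton or undergo a 1,2-hydride shift to a 1,3-diketone before the 1,1-disubstituted alkene reaches C8 through the boat. The fallback sets out from 9 and comes back at 12, and closes the same bond by enolate alkylation instead of cation capture. Ene-type allylic chlorination of the isopropenyl group (Ca(OCl)2, CO2, CH2Cl2–H2O) gives (1S,4R,6S)-1-(but-3-en-1-yl)-4-(3-chloroprop-1-en-2-yl)-7-oxabicyclo[4.1.0]heptan-2-one F1. SmI2 (THF–HMPA, −78 °C) then cleaves the C8–O bond reductively, and the samarium enolate C-alkylates the tethered allylic chloride from the isopropenyl face to give (1S,4R,7S)-1-(but-3-en-1-yl)-7-hydroxy-5-methylidenebicyclo[2.2.2]octan-2-one F2. Et3SiCl and imidazole give 12.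

Step 9. The hindered alkenyllithium may enolise the keto ester instead of adding to it. The fallback sets out from 12 and comes back at 17, and replaces carbonyl addition by cross-coupling and acid lactonization. KN(SiMe3)2 and PhNTf2 give 1-(but-3-en-1-yl)-5-methylidene-7-(triethylsilyloxy)bicyclo[2.2.2]oct-2-en-2-yl trifluoromethanesulfonate F3. Suzuki–Miyaura coupling with methyl 4-(4,4,5,5-tetramethyl-1,3,2-dioxaborolan-2-yl)pent-4-enoate (Pd(PPh3)4, K3PO4, dioxane–H2O) gives methyl 4-[1-(but-3-en-1-yl)-5-methylidene-7-(triethylsilyloxy)bicyclo[2.2.2]oct-2-en-2-yl]pent-4-enoate F4. LiOH gives 4-[1-(but-3-en-1-yl)-5-methylidene-7-(triethylsilyloxy)bicyclo[2.2.2]oct-2-en-2-yl]pent-4-enoic acid F5, and catalytic camphorsulfonic acid adds the acid across the 1,1-disubstituted alkene (Markovnikov) to give 17.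

Step 12. Ring B may close on the wrong face, the prenyl group may attack C11, the C4 cation may give the isopropylidene isomer, or the allylic C15 hydroxyl may ionise. The fallback sets out from 20 and comes back at 22, and separates ring B closure from lactonization using a radical instead of a cation for the C5–C10 bond. Pd(PPh3)4 and Et3N (THF, reflux) open the allylic lactone by ionisation and β-hydride elimination to 4-[6-hydroxy-1-(4-methylpent-3-en-1-yl)-5-methylidene-7-(triethylsilyloxy)bicyclo[2.2.2]oct-2-en-2-yl]pent-4-enoic acid F6. Hydrogen-atom-transfer cycloisomerisation (Co(salen)Cl catalytic, PhSiH3, benzene) puts hydrogen on the diene terminus, the C10 allylic radical closes ring B on the prenyl group in a 6-exo mode, and the alkene is returned as isopropenyl, giving the seco acid 21, which is isolated here. TsOH·H2O in benzene then lactonises at C9 and removes the silyl group to give 22.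

Further compounds
F1 | step 7 | (1S,4R,6S)-1-(but-3-en-1-yl)-4-(3-chloroprop-1-en-2-yl)-7-oxabicyclo[4.1.0]heptan-2-one | O=C1C[C@H](C(=C)CCl)C[C@@H]2O[C@]12CCC=C
F2 | step 7 | (1S,4R,7S)-1-(but-3-en-1-yl)-7-hydroxy-5-methylidenebicyclo[2.2.2]octan-2-one | C=C1C[C@]2(CCC=C)C(=O)C[C@H]1C[C@@H]2O
F3 | step 9 | 1-(but-3-en-1-yl)-5-methylidene-7-(triethylsilyloxy)bicyclo[2.2.2]oct-2-en-2-yl trifluoromethanesulfonate | C=C1C[C@]2(CCC=C)C(OS(=O)(=O)C(F)(F)F)=C[C@H]1C[C@@H]2O[Si](CC)(CC)CC
F4 | step 9 | methyl 4-[1-(but-3-en-1-yl)-5-methylidene-7-(triethylsilyloxy)bicyclo[2.2.2]oct-2-en-2-yl]pent-4-enoate | C=C1C[C@]2(CCC=C)C(C(=C)CCC(=O)OC)=C[C@H]1C[C@@H]2O[Si](CC)(CC)CC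
F5 | step 9 | 4-[1-(but-3-en-1-yl)-5-methylidene-7-(triethylsilyloxy)bicyclo[2.2.2]oct-2-en-2-yl]pent-4-enoic acid | C=C1C[C@]2(CCC=C)C(C(=C)CCC(=O)O)=C[C@H]1C[C@@H]2O[Si](CC)(CC)CC
F6 | step 12 | 4-[6-hydroxy-1-(4-methylpent-3-en-1-yl)-5-methylidene-7-(triethylsilyloxy)bicyclo[2.2.2]oct-2-en-2-yl]pent-4-enoic acid | C=C1[C@H](O)[C@]2(CCC=C(C)C)C(C(=C)CCC(=O)O)=C[C@H]1C[C@@H]2O[Si](CC)(CC)CC
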